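## Retrosynthetic overview

1. Last bond: the C8 ester, made by Mitsunobu inversion of an 8α-alcohol with (2R,3R)-epoxyangelic acid, whose own oxirane is made separately by Sharpless epoxidation of angelyl alcohol.
2. Key disconnection C7–C8: the ten-membered carbocycle (C1–C10) is closed by a CrCl2-mediated intramolecular carbonyl allylation of a C8 aldehyde by a 3-(bromomethyl)butenolide. Enabling feature: in the α-methylene-γ-butyrolactone ring (C6, C7, C11, C12, O) the triad C13=C11–C7 is an allyl unit and the oxygen-bearing C8 sits on its γ-carbon C7, so the C7–C8 bond, the C8 carbinol, the C7 stereocenter and the exocyclic C11=C13 methylene are one allylation retron.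
3. Cyclization precursor: the lactone ring as a butenolide by ring-closing metathesis on the C6 carbinol; the C1–C10 oxirane by Shi epoxidation of the acyclic E-alkene; C3 by CBS reduction of a (Z)-enone.
4. C3–C4 by Nozaki–Hiyama–Kishi coupling of a (Z)-vinyl iodide (Red-Al/I2 on a resolved propargylic alcohol that carries C6) with a C1–C3/C8–C10 aldehyde built by carboalumination of a butynyl ether and opening of oxirane.
5. Ring order: C1–C10 oxirane, then the lactone, then the ten-membered ring; no ring is closed after it.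

Key step: step 23

Remark: atoms are numbered as in germacranolides (C1–C10 ring, C11–C13 lactone carbons, lactone oxygen on C6, C14/C15 the methyls on C10/C4). The ring closure is assumed to follow the closed chair transition state of carbonyl allylations, which places the new C8 hydroxyl α.

## Route

Step 1
Reactants: 1 methyl (2Z)-2-methylbut-2-enoate (methyl angelate)
Product: 2 (2Z)-2-methylbut-2-en-1-ol
Conditions: i-Bu2AlH (2.2 equiv), CH2Cl2, −78 → 0 °C; aqueous Rochelle salt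
Reagents that add atoms: none
Why: DIBAL-H 1,2-reduction of the unsaturated ester gives the allylic alcohol and leaves the Z-alkene untouched; no stereocenter is formed.

Step 2
Reactants: 2 (2Z)-2-methylbut-2-en-1-ol
Product: 3 [(2S,3R)-2,3-dimethyloxiran-2-yl]methanol
Conditions: Ti(OiPr)4 (cat.), L-(+)-diethyl tartrate (cat.), t-BuOOH, 4 Å molecular sieves, CH2Cl2, −20 °C
Reagents that add atoms: tert-butyl hydroperoxide CC(C)(C)OO
Why: Sharpless asymmetric epoxidation; syn oxygen transfer keeps CH2OH and the C3 methyl cis, and the titanium L-(+)-tartrate catalyst selects the alkene face that makes C2 S (its usual sense for primary allylic alcohols), which for this Z-alkene means (2S,3R).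

Step 3
Reactants: 3 [(2S,3R)-2,3-dimethyloxiran-2-yl]methanol
Product: 4 (2R,3R)-2,3-dimethyloxirane-2-carboxylic acid
Conditions: RuCl3·xH2O (cat.), NaIO4, CCl4–MeCN–H2O, 0 °C → rt
Reagents that add atoms: sodium periodate [Na+].[O-]I(=O)(=O)=O; water O
Why: Ruthenium tetroxide oxidation (RuCl3/NaIO4) of the primary alcohol to the acid should spare the electron-poor oxirane; both stereocenters are untouched and C2 becomes R only because CH2OH turns into COOH.

Step 4
Reactants: 5 ethyl 2-(hydroxymethyl)prop-2-enoate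
Product: 6 ethyl 2-({[tert-butyl(dimethyl)silyl]oxy}methyl)prop-2-enoate
Conditions: TBSCl, imidazole, DMF, 0 °C → rt
Reagents that add atoms: tert-butyl(chloro)dimethylsilane CC(C)(C)[Si](C)(C)Cl
Why: Standard silylation of a primary allylic alcohol.

Step 5
Reactants: 6 ethyl 2-({[tert-butyl(dimethyl)silyl]oxy}methyl)prop-2-enoate
Product: 7 2-({[tert-butyl(dimethyl)silyl]oxy}methyl)prop-2-enoic acid
Conditions: LiOH·H2O, THF–H2O, 0 °C → rt; then 1 M HCl to pH 4 at 0 °C
Reagents that add atoms: lithium hydroxide [Li+].[OH-]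
Why: Saponification of the ethyl ester; the primary silyl ether should survive cold aqueous hydroxide and brief mild acidification.

Step 6
Reactants: 8 but-3-yn-1-ol
Product: 9 1-[(but-3-yn-1-yloxy)methyl]-4-methoxybenzene
Conditions: NaH (1.05 equiv), THF–DMF, 0 °C; 4-methoxybenzyl chloride, Bu4NI (cat.), 0 °C → rt
Reagents that add atoms: 4-methoxybenzyl chloride COc1ccc(CCl)cc1
Why: Williamson etherification of the alkoxide; one equivalent of base leaves the alkyne C–H alone.

Step 7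
Reactants: 9 1-[(but-3-yn-1-yloxy)methyl]-4-methoxybenzene; 10 oxirane
Product: 13 (3E)-6-[(4-methoxybenzyl)oxy]-4-methylhex-3-en-1-ol, via alkenylalane 11 (not isolated), via lithium alanate 12 (not isolated)
Conditions: Me3Al, Cp2ZrCl2 (cat.), CH2Cl2, 0 °C → rt; then n-BuLi, THF–hexane, −78 °C; then oxirane, −78 → 0 °C; dilute HCl work-up
Reagents that add atoms: trimethylaluminium C[Al](C)C
Why: Zirconium-catalysed carboalumination (Negishi) adds CH3 and Al syn across the terminal alkyne with Al at the terminus, which fixes the E-trisubstituted C1=C10 alkene with the C14 methyl, and the butyl alanate opens oxirane with retention at the alkenyl carbon.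

Step 8
Reactants: 13 (3E)-6-[(4-methoxybenzyl)oxy]-4-methylhex-3-en-1-ol
Product: 14 (3E)-6-[(4-methoxybenzyl)oxy]-4-methylhex-3-enal
Conditions: Dess–Martin periodinane, NaHCO3, CH2Cl2, 0 °C; used crude
Reagents that add atoms: none
Why: Buffered Dess–Martin oxidation is neutral enough to avoid migration of the β,γ-alkene into conjugation.

Step 9
Reactants: 15 prop-2-enal (acrolein); 16 bromo(prop-1-yn-1-yl)magnesium
Product: 17 rac-hex-1-en-4-yn-3-ol
Conditions: THF, −78 → 0 °C; aqueous NH4Cl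
Reagents that add atoms: none
Why: 1,2-Addition of the alkynyl Grignard reagent to the enal gives the racemic vinyl propynyl carbinol.

Step 10
Reactants: 17 rac-hex-1-en-4-yn-3-ol
Product: 18 (3S)-hex-1-en-4-yn-3-ol
Conditions: Ti(OiPr)4, L-(+)-diisopropyl tartrate, t-BuOOH (0.6 equiv), 4 Å molecular sieves, CH2Cl2, −20 °C, run past half conversion
Reagents that add atoms: none
Why: Sharpless kinetic resolution; with the L-(+)-tartrate catalyst the (3R) enantiomer should be epoxidised at its vinyl group much faster, so the (3S) alcohol, which carries the future C6 configuration, is recovered.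

Step 11
Reactants: 18 (3S)-hex-1-en-4-yn-3-ol
Product: 20 (3S,4Z)-5-iodohexa-1,4-dien-3-ol, via alkenylaluminate 19 (not isolated)
Conditions: NaAlH2(OCH2CH2OCH3)2 (Red-Al), THF, 0 °C → rt; then I2, THF, −78 → 0 °C
Reagents that add atoms: iodine II
Why: Hydroxyl-directed trans-hydroalumination of the propargylic alkyne (H to C5, Al to C4 in a five-membered chelate) and iodinolysis with retention give the vinyl iodide with C6 and I cis, which is the (Z)-C4=C5 geometry of the target; C6 is untouched.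

Step 12
Reactants: 20 (3S,4Z)-5-iodohexa-1,4-dien-3-ol; 7 2-({[tert-butyl(dimethyl)silyl]oxy}methyl)prop-2-enoic acid
Product: 21 (3S,4Z)-5-iodohexa-1,4-dien-3-yl 2-({[tert-butyl(dimethyl)silyl]oxy}methyl)prop-2-enoate
Conditions: EDC·HCl, DMAP (cat.), CH2Cl2, 0 °C → rt
Reagents that add atoms: none
Why: Steglich-type carbodiimide esterification forms the acyl–oxygen bond, so the C6 stereocenter is not touched.

Step 13
Reactants: 21 (3S,4Z)-5-iodohexa-1,4-dien-3-yl 2-({[tert-butyl(dimethyl)silyl]oxy}methyl)prop-2-enoate; 14 (3E)-6-[(4-methoxybenzyl)oxy]-4-methylhex-3-enal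
Product: 22 (3S,4Z,8E)-6-hydroxy-11-[(4-methoxybenzyl)oxy]-5,9-dimethylundeca-1,4,8-trien-3-yl 2-({[tert-butyl(dimethyl)silyl]oxy}methyl)prop-2-enoate (both epimers at the new carbinol, C3 of the germacrane numbering)
Conditions: CrCl2 (4 equiv), NiCl2 (cat.), DMSO, rt
Reagents that add atoms: none
Why: Nozaki–Hiyama–Kishi coupling; zerovalent nickel inserts into the C–I bond with retention, the alkenyl group passes to trivalent chromium and adds only to the aldehyde, so the Z-alkene is kept and the esters survive; the C3 configuration is not controlled here and is set in steps 14 and 15.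

Step 14
Reactants: 22 (3S,4Z,8E)-6-hydroxy-11-[(4-methoxybenzyl)oxy]-5,9-dimethylundeca-1,4,8-trien-3-yl 2-({[tert-butyl(dimethyl)silyl]oxy}methyl)prop-2-enoate
Product: 23 (3S,4Z,8E)-11-[(4-methoxybenzyl)oxy]-5,9-dimethyl-6-oxoundeca-1,4,8-trien-3-yl 2-({[tert-butyl(dimethyl)silyl]oxy}methyl)prop-2-enoate
Conditions: Dess–Martin periodinane, NaHCO3, CH2Cl2, 0 °C
Reagents that add atoms: none
Why: Dess–Martin oxidation converges both carbinol epimers to one (Z)-enone under neutral conditions that should not isomerise either alkene.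

Step 15
Reactants: 23 (3S,4Z,8E)-11-[(4-methoxybenzyl)oxy]-5,9-dimethyl-6-oxoundeca-1,4,8-trien-3-yl 2-({[tert-butyl(dimethyl)silyl]oxy}methyl)prop-2-enoate
Product: 24 (3S,4Z,6S,8E)-6-hydroxy-11-[(4-methoxybenzyl)oxy]-5,9-dimethylundeca-1,4,8-trien-3-yl 2-({[tert-butyl(dimethyl)silyl]oxy}methyl)prop-2-enoate
Conditions: (R)-2-methyl-CBS-oxazaborolidine (0.5 equiv), catecholborane, toluene, −78 °C
Reagents that add atoms: none
Why: Corey–Bakshi–Shibata reduction; the ketone binds the catalyst with its α-branched alkenyl group (C4) as the large substituent, and the (R)-catalyst then delivers hydride to give the (S) carbinol at C3 under reagent control.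

Step 16
Reactants: 24 (3S,4Z,6S,8E)-6-hydroxy-11-[(4-methoxybenzyl)oxy]-5,9-dimethylundeca-1,4,8-trien-3-yl 2-({[tert-butyl(dimethyl)silyl]oxy}methyl)prop-2-enoate; 25 2-methylpropanoyl chloride
Product: 26 (3S,4Z,6S,8E)-11-[(4-methoxybenzyl)oxy]-5,9-dimethyl-6-[(2-methylpropanoyl)oxy]undeca-1,4,8-trien-3-yl 2-({[tert-butyl(dimethyl)silyl]oxy}methyl)prop-2-enoate
Conditions: Et3N, DMAP (cat.), CH2Cl2, 0 °C
Reagents that add atoms: none
Why: Acylation of the allylic alcohol with the acid chloride installs the C3 isobutyrate with retention.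

Step 17
Reactants: 26 (3S,4Z,6S,8E)-11-[(4-methoxybenzyl)oxy]-5,9-dimethyl-6-[(2-methylpropanoyl)oxy]undeca-1,4,8-trien-3-yl 2-({[tert-butyl(dimethyl)silyl]oxy}methyl)prop-2-enoate
Product: 27 (3S,4Z,6S)-7-[(2R,3R)-3-{2-[(4-methoxybenzyl)oxy]ethyl}-3-methyloxiran-2-yl]-5-methyl-6-[(2-methylpropanoyl)oxy]hepta-1,4-dien-3-yl 2-({[tert-butyl(dimethyl)silyl]oxy}methyl)prop-2-enoate
Conditions: D-fructose-derived Shi ketone (1,2:4,5-di-O-isopropylidene-β-D-erythro-2,3-hexodiulo-2,6-pyranose, 30 mol %), KHSO5 (Oxone), K2CO3, Bu4NHSO4 (cat.), Na2B4O7–Na2EDTA buffer (pH about 10.5), MeCN–CH2(OMe)2–H2O, 0 °C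
Reagents that add atoms: potassium peroxymonosulfate [K+].[O-]S(=O)(=O)OO
Why: Shi asymmetric epoxidation through a chiral dioxirane and a spiro transition state; only the electron-rich C1=C10 alkene should react (C4=C5 is deactivated by two allylic esters, the vinyl and acrylate groups are poor substrates), and the D-fructose-derived ketone gives the (R,R) epoxide of an E-alkene, here (1R,10R), with C2 and C9 kept trans.

Step 18
Reactants: 27 (3S,4Z,6S)-7-[(2R,3R)-3-{2-[(4-methoxybenzyl)oxy]ethyl}-3-methyloxiran-2-yl]-5-methyl-6-[(2-methylpropanoyl)oxy]hepta-1,4-dien-3-yl 2-({[tert-butyl(dimethyl)silyl]oxy}methyl)prop-2-enoate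
Product: 28 (2S,3Z)-4-[(2R)-4-({[tert-butyl(dimethyl)silyl]oxy}methyl)-5-oxo-2,5-dihydrofuran-2-yl]-1-[(2R,3R)-3-{2-[(4-methoxybenzyl)oxy]ethyl}-3-methyloxiran-2-yl]-3-methylbut-3-en-2-yl 2-methylpropanoate
Conditions: second-generation Grubbs catalyst (H2IMes)(PCy3)Cl2Ru=CHPh (10 mol %), toluene, 60 °C
Reagents that add atoms: none
Why: Ring-closing metathesis between the C6 vinyl group and the 1,1-disubstituted acrylate closes the five-membered butenolide (C7=C11); the trisubstituted alkenes and the oxirane are spectators and C6 is unchanged (its descriptor becomes R only by priority change).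

Step 19
Reactants: 28 (2S,3Z)-4-[(2R)-4-({[tert-butyl(dimethyl)silyl]oxy}methyl)-5-oxo-2,5-dihydrofuran-2-yl]-1-[(2R,3R)-3-{2-[(4-methoxybenzyl)oxy]ethyl}-3-methyloxiran-2-yl]-3-methylbut-3-en-2-yl 2-methylpropanoate
Product: 29 (2S,3Z)-4-[(2R)-4-(hydroxymethyl)-5-oxo-2,5-dihydrofuran-2-yl]-1-[(2R,3R)-3-{2-[(4-methoxybenzyl)oxy]ethyl}-3-methyloxiran-2-yl]-3-methylbut-3-en-2-yl 2-methylpropanoate
Conditions: Bu4NF, AcOH (1:1), THF, 0 °C
Reagents that add atoms: none
Why: Fluoride desilylation of the primary allylic silyl ether; the acetic acid buffer should prevent deprotonation at C6 of the butenolide and opening of the oxirane.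

Step 20
Reactants: 29 (2S,3Z)-4-[(2R)-4-(hydroxymethyl)-5-oxo-2,5-dihydrofuran-2-yl]-1-[(2R,3R)-3-{2-[(4-methoxybenzyl)oxy]ethyl}-3-methyloxiran-2-yl]-3-methylbut-3-en-2-yl 2-methylpropanoate
Product: 30 (2S,3Z)-4-[(2R)-4-(bromomethyl)-5-oxo-2,5-dihydrofuran-2-yl]-1-[(2R,3R)-3-{2-[(4-methoxybenzyl)oxy]ethyl}-3-methyloxiran-2-yl]-3-methylbut-3-en-2-yl 2-methylpropanoate
Conditions: CBr4, PPh3, 2,6-lutidine, CH2Cl2, 0 °C
Reagents that add atoms: carbon tetrabromide BrC(Br)(Br)Br
Why: Appel bromination of the primary allylic alcohol under neutral conditions gives the C13 bromide without touching the oxirane or the esters.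

Step 21
Reactants: 30 (2S,3Z)-4-[(2R)-4-(bromomethyl)-5-oxo-2,5-dihydrofuran-2-yl]-1-[(2R,3R)-3-{2-[(4-methoxybenzyl)oxy]ethyl}-3-methyloxiran-2-yl]-3-methylbut-3-en-2-yl 2-methylpropanoate
Product: 31 (2S,3Z)-4-[(2R)-4-(bromomethyl)-5-oxo-2,5-dihydrofuran-2-yl]-1-[(2R,3R)-3-(2-hydroxyethyl)-3-methyloxiran-2-yl]-3-methylbut-3-en-2-yl 2-methylpropanoate
Conditions: DDQ, CH2Cl2–pH 7 phosphate buffer, 0 °C
Reagents that add atoms: none
Why: Oxidative cleavage of the 4-methoxybenzyl ether by DDQ under buffered conditions frees the C8 hydroxyl and leaves the allylic bromide, oxirane and esters intact.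

Step 22
Reactants: 31 (2S,3Z)-4-[(2R)-4-(bromomethyl)-5-oxo-2,5-dihydrofuran-2-yl]-1-[(2R,3R)-3-(2-hydroxyethyl)-3-methyloxiran-2-yl]-3-methylbut-3-en-2-yl 2-methylpropanoate
Product: 32 (2S,3Z)-4-[(2R)-4-(bromomethyl)-5-oxo-2,5-dihydrofuran-2-yl]-3-methyl-1-[(2R,3R)-3-methyl-3-(2-oxoethyl)oxiran-2-yl]but-3-en-2-yl 2-methylpropanoate
Conditions: Dess–Martin periodinane, NaHCO3, CH2Cl2, 0 °C; filtered and used at once
Reagents that add atoms: none
Why: Buffered Dess–Martin oxidation gives the β,γ-epoxy aldehyde without base, which would open the oxirane by elimination.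

Step 23
Reactants: 32 (2S,3Z)-4-[(2R)-4-(bromomethyl)-5-oxo-2,5-dihydrofuran-2-yl]-3-methyl-1-[(2R,3R)-3-methyl-3-(2-oxoethyl)oxiran-2-yl]but-3-en-2-yl 2-methylpropanoate
Product: 34 (1R,3S,6R,7R,8S,10R)-1,10-epoxy-8-hydroxy-3-[(2-methylpropanoyl)oxy]germacra-4(Z),11(13)-dien-12,6-olide (the 8α-alcohol), via allylchromium 33 (not isolated)
Conditions: CrCl2 (10 equiv), degassed DMF–THF, 0.002 M, rt, slow addition of 32
Reagents that add atoms: none
Why: Two equivalents of CrCl2 insert into the C13–Br bond to give allylchromium 33 (trivalent chromium), which attacks the tethered C8 aldehyde through its γ-carbon C7 in a closed six-membered transition state, forming C7–C8, moving the alkene from C7=C11 to the exocyclic C11=C13 and leaving the C8 alkoxide; the closest known reaction type is the Nozaki–Hiyama–Kishi (Barbier-type) allylation of aldehydes by 2-(alkoxycarbonyl)allyl bromides, known between 3-(bromomethyl)butenolides and aldehydes and as a closure of ten-membered germacranolide rings. The only ring closed is the ten-membered carbocycle, by exo-trig attack on the aldehyde carbonyl. C7 is set by addition to the butenolide face opposite the C6–C5 bond, which gives the trans ring fusion and avoids an eclipsed C5–C6–C7–C8 torsion in the forming ring. C8 is set by the chair transition state: the lactone locks the allyl unit in the E-type geometry (C6 trans to C13) and the C9 tether sits pseudo-equatorial, which should give the 7,8-anti alcohol, (8S), the epimer that step 24 inverts. The step needs γ- over α-attack (inherent in the closed transition state), ring closure over intermolecular coupling (high dilution, slow addition) and survival of the β,γ-epoxy aldehyde (non-basic medium, freshly made aldehyde).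

Step 24
Reactants: 34 (1R,3S,6R,7R,8S,10R)-1,10-epoxy-8-hydroxy-3-[(2-methylpropanoyl)oxy]germacra-4(Z),11(13)-dien-12,6-olide; 4 (2R,3R)-2,3-dimethyloxirane-2-carboxylic acid
Product: 35 (1R,3S,6R,7R,8R,10R)-8-{[(2R,3R)-2,3-dimethyloxiran-2-yl]carbonyloxy}-1,10-epoxy-3-[(2-methylpropanoyl)oxy]germacra-4(Z),11(13)-dien-12,6-olide (CNP0117882.2)
Conditions: PPh3, DIAD, toluene, 0 °C → rt
Reagents that add atoms: none
Why: Mitsunobu esterification; the carboxylate of the fairly acidic glycidic acid displaces the oxyphosphonium of the 8α-alcohol by SN2 with inversion, giving the (8R) ester, while H7 lies syn to the leaving group so elimination toward C7 is disfavoured.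

## Compound list

1 | methyl (2Z)-2-methylbut-2-enoate (methyl angelate) | C/C=C(/C)C(=O)OC | starting material
2 | (2Z)-2-methylbut-2-en-1-ol | C/C=C(/C)CO | intermediate
3 | [(2S,3R)-2,3-dimethyloxiran-2-yl]methanol | OC[C@]1(C)O[C@@H]1C | intermediate
4 | (2R,3R)-2,3-dimethyloxirane-2-carboxylic acid | OC(=O)[C@]1(C)O[C@@H]1C | intermediate
5 | ethyl 2-(hydroxymethyl)prop-2-enoate | C=C(CO)C(=O)OCC | starting material
6 | ethyl 2-({[tert-butyl(dimethyl)silyl]oxy}methyl)prop-2-enoate | C=C(CO[Si](C)(C)C(C)(C)C)C(=O)OCC | intermediate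
7 | 2-({[tert-butyl(dimethyl)silyl]oxy}methyl)prop-2-enoic acid | C=C(CO[Si](C)(C)C(C)(C)C)C(=O)O | intermediate
8 | but-3-yn-1-ol | C#CCCO | starting material
9 | 1-[(but-3-yn-1-yloxy)methyl]-4-methoxybenzene | C#CCCOCc1ccc(OC)cc1 | intermediate
10 | oxirane | C1CO1 | starting material
11 | {(1E)-4-[(4-methoxybenzyl)oxy]-2-methylbut-1-en-1-yl}dimethylalane | C[Al](C)/C=C(\C)CCOCc1ccc(OC)cc1 | intermediate (not isolated)
12 | lithium butyl{(1E)-4-[(4-methoxybenzyl)oxy]-2-methylbut-1-en-1-yl}dimethylalanate | [Li+].CCCC[Al-](C)(C)/C=C(\C)CCOCc1ccc(OC)cc1 | intermediate (not isolated)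
13 | (3E)-6-[(4-methoxybenzyl)oxy]-4-methylhex-3-en-1-ol | OCC/C=C(\C)CCOCc1ccc(OC)cc1 | intermediate
14 | (3E)-6-[(4-methoxybenzyl)oxy]-4-methylhex-3-enal | O=CC/C=C(\C)CCOCc1ccc(OC)cc1 | intermediate
15 | prop-2-enal (acrolein) | C=CC=O | starting material
16 | bromo(prop-1-yn-1-yl)magnesium | CC#C[Mg]Br | starting material
17 | rac-hex-1-en-4-yn-3-ol | OC(C=C)C#CC | intermediate
18 | (3S)-hex-1-en-4-yn-3-ol | O[C@@H](C=C)C#CC | intermediate
19 | sodium (5S)-2,2-bis(2-methoxyethoxy)-3-methyl-5-vinyl-2,5-dihydro-1,2-oxaaluminol-2-uide (alkenylaluminate chelate) | [Na+].C=C[C@@H]1O[Al-](OCCOC)(OCCOC)C(C)=C1 | intermediate (not isolated)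
20 | (3S,4Z)-5-iodohexa-1,4-dien-3-ol | O[C@@H](C=C)/C=C(/C)I | intermediate
21 | (3S,4Z)-5-iodohexa-1,4-dien-3-yl 2-({[tert-butyl(dimethyl)silyl]oxy}methyl)prop-2-enoate | C=C(CO[Si](C)(C)C(C)(C)C)C(=O)O[C@@H](C=C)/C=C(/C)I | intermediate
22 | (3S,4Z,8E)-6-hydroxy-11-[(4-methoxybenzyl)oxy]-5,9-dimethylundeca-1,4,8-trien-3-yl 2-({[tert-butyl(dimethyl)silyl]oxy}methyl)prop-2-enoate, both epimers at C6 of the chain | C=C(CO[Si](C)(C)C(C)(C)C)C(=O)O[C@@H](C=C)/C=C(/C)C(O)C/C=C(\C)CCOCc1ccc(OC)cc1 | intermediate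
23 | (3S,4Z,8E)-11-[(4-methoxybenzyl)oxy]-5,9-dimethyl-6-oxoundeca-1,4,8-trien-3-yl 2-({[tert-butyl(dimethyl)silyl]oxy}methyl)prop-2-enoate | C=C(CO[Si](C)(C)C(C)(C)C)C(=O)O[C@@H](C=C)/C=C(/C)C(=O)C/C=C(\C)CCOCc1ccc(OC)cc1 | intermediate
24 | (3S,4Z,6S,8E)-6-hydroxy-11-[(4-methoxybenzyl)oxy]-5,9-dimethylundeca-1,4,8-trien-3-yl 2-({[tert-butyl(dimethyl)silyl]oxy}methyl)prop-2-enoate | C=C(CO[Si](C)(C)C(C)(C)C)C(=O)O[C@@H](C=C)/C=C(/C)[C@@H](O)C/C=C(\C)CCOCc1ccc(OC)cc1 | intermediate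
25 | 2-methylpropanoyl chloride | CC(C)C(Cl)=O | starting material
26 | (3S,4Z,6S,8E)-11-[(4-methoxybenzyl)oxy]-5,9-dimethyl-6-[(2-methylpropanoyl)oxy]undeca-1,4,8-trien-3-yl 2-({[tert-butyl(dimethyl)silyl]oxy}methyl)prop-2-enoate | C=C(CO[Si](C)(C)C(C)(C)C)C(=O)O[C@@H](C=C)/C=C(/C)[C@@H](OC(=O)C(C)C)C/C=C(\C)CCOCc1ccc(OC)cc1 | intermediate
27 | (3S,4Z,6S)-7-[(2R,3R)-3-{2-[(4-methoxybenzyl)oxy]ethyl}-3-methyloxiran-2-yl]-5-methyl-6-[(2-methylpropanoyl)oxy]hepta-1,4-dien-3-yl 2-({[tert-butyl(dimethyl)silyl]oxy}methyl)prop-2-enoate | C=C(CO[Si](C)(C)C(C)(C)C)C(=O)O[C@@H](C=C)/C=C(/C)[C@@H](OC(=O)C(C)C)C[C@H]1O[C@]1(C)CCOCc2ccc(OC)cc2 | intermediate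
28 | (2S,3Z)-4-[(2R)-4-({[tert-butyl(dimethyl)silyl]oxy}methyl)-5-oxo-2,5-dihydrofuran-2-yl]-1-[(2R,3R)-3-{2-[(4-methoxybenzyl)oxy]ethyl}-3-methyloxiran-2-yl]-3-methylbut-3-en-2-yl 2-methylpropanoate | O=C1O[C@@H](C=C1CO[Si](C)(C)C(C)(C)C)/C=C(/C)[C@@H](OC(=O)C(C)C)C[C@H]2O[C@]2(C)CCOCc3ccc(OC)cc3 | intermediate
29 | (2S,3Z)-4-[(2R)-4-(hydroxymethyl)-5-oxo-2,5-dihydrofuran-2-yl]-1-[(2R,3R)-3-{2-[(4-methoxybenzyl)oxy]ethyl}-3-methyloxiran-2-yl]-3-methylbut-3-en-2-yl 2-methylpropanoate | O=C1O[C@@H](C=C1CO)/C=C(/C)[C@@H](OC(=O)C(C)C)C[C@H]2O[C@]2(C)CCOCc3ccc(OC)cc3 | intermediate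
30 | (2S,3Z)-4-[(2R)-4-(bromomethyl)-5-oxo-2,5-dihydrofuran-2-yl]-1-[(2R,3R)-3-{2-[(4-methoxybenzyl)oxy]ethyl}-3-methyloxiran-2-yl]-3-methylbut-3-en-2-yl 2-methylpropanoate | O=C1O[C@@H](C=C1CBr)/C=C(/C)[C@@H](OC(=O)C(C)C)C[C@H]2O[C@]2(C)CCOCc3ccc(OC)cc3 | intermediate
31 | (2S,3Z)-4-[(2R)-4-(bromomethyl)-5-oxo-2,5-dihydrofuran-2-yl]-1-[(2R,3R)-3-(2-hydroxyethyl)-3-methyloxiran-2-yl]-3-methylbut-3-en-2-yl 2-methylpropanoate | O=C1O[C@@H](C=C1CBr)/C=C(/C)[C@@H](OC(=O)C(C)C)C[C@H]2O[C@]2(C)CCO | intermediate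
32 | (2S,3Z)-4-[(2R)-4-(bromomethyl)-5-oxo-2,5-dihydrofuran-2-yl]-3-methyl-1-[(2R,3R)-3-methyl-3-(2-oxoethyl)oxiran-2-yl]but-3-en-2-yl 2-methylpropanoate | O=C1O[C@@H](C=C1CBr)/C=C(/C)[C@@H](OC(=O)C(C)C)C[C@H]2O[C@]2(C)CC=O | intermediate
33 | dichloro(butenolid-3-ylmethyl)chromium derived from 32 (C13–CrCl2 in place of C13–Br) | O=C1O[C@@H](C=C1C[Cr](Cl)Cl)/C=C(/C)[C@@H](OC(=O)C(C)C)C[C@H]2O[C@]2(C)CC=O | intermediate (not isolated)
34 | (1R,3S,6R,7R,8S,10R)-1,10-epoxy-8-hydroxy-3-[(2-methylpropanoyl)oxy]germacra-4(Z),11(13)-dien-12,6-olide | C=C1C(=O)O[C@@H]2/C=C(/C)[C@@H](OC(=O)C(C)C)C[C@H]3O[C@]3(C)C[C@H](O)[C@@H]12 | intermediate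
35 | (1R,3S,6R,7R,8R,10R)-8-{[(2R,3R)-2,3-dimethyloxiran-2-yl]carbonyloxy}-1,10-epoxy-3-[(2-methylpropanoyl)oxy]germacra-4(Z),11(13)-dien-12,6-olide (CNP0117882.2) | C=C1C(=O)O[C@@H]2/C=C(/C)[C@@H](OC(=O)C(C)C)C[C@H]3O[C@]3(C)C[C@@H](OC(=O)[C@]3(C)O[C@@H]3C)[C@@H]12 | target

## Step count and risks

Total step count: 24. Longest linear sequence: 16 steps (steps 9 to 24, from acrolein).

Steps most likely to fail:

Step 23 (ring closure). The β,γ-epoxy aldehyde may open by elimination or under the Lewis-acidic chromium salts, or the allylmetal may couple between molecules before the chain folds. The fallback closes the same C7–C8 bond without a reducing metal, by intramolecular allylboration. It sets out from bromide 30: borylation with B2pin2 and Pd2(dba)3 (cat.) in DMSO should give the pinacol allylboronate F1. DDQ cleavage of the 4-methoxybenzyl ether then gives the alcohol F2, and buffered Dess–Martin oxidation gives the aldehyde F3. Warmed in toluene at high dilution, F3 should close through the same closed chair transition state and, after cleavage of the borate on work-up, come back to the route at 34.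

Step 24 (inverting esterification). The activated C8 alcohol may eliminate toward C9, or the hindered carboxylate may fail to displace at the ring carbon. The fallback inverts C8 by oxidation and reduction and then acylates with retention. It sets out from 34: buffered Dess–Martin oxidation should give the 8-ketone F4. Luche reduction (NaBH4, CeCl3·7H2O, MeOH, −78 °C), with hydride arriving on the face of H7 away from the lactone carbon C11, should give the 8β-alcohol F5. Yamaguchi esterification of F5 with acid 4 (2,4,6-trichlorobenzoyl chloride, Et3N, DMAP, toluene) comes back to the route at 35. The same esterification serves if the ring closure should deliver the 8β-alcohol directly.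

Step 17 (Shi epoxidation). A second alkene may be oxidised, or the esters may hydrolyse at the basic pH. The fallback epoxidises before the fragments are joined, where only one alkene is present. It sets out from 13: Shi epoxidation with the same ketone should give the epoxy alcohol F6, and buffered Dess–Martin oxidation the epoxy aldehyde F7. Nozaki–Hiyama–Kishi coupling of F7 with vinyl iodide 21 gives the carbinol mixture F8; Dess–Martin oxidation gives the enone F9, and CBS reduction with the (R)-catalyst the (S)-alcohol F10. Acylation of F10 with 25 comes back to the route at 27.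

## Further compounds

F1 | step 23 | (2S,3Z)-1-[(2R,3R)-3-{2-[(4-methoxybenzyl)oxy]ethyl}-3-methyloxiran-2-yl]-3-methyl-4-{(2R)-5-oxo-4-[(4,4,5,5-tetramethyl-1,3,2-dioxaborolan-2-yl)methyl]-2,5-dihydrofuran-2-yl}but-3-en-2-yl 2-methylpropanoate | O=C1O[C@@H](C=C1CB2OC(C)(C)C(C)(C)O2)/C=C(/C)[C@@H](OC(=O)C(C)C)C[C@H]3O[C@]3(C)CCOCc4ccc(OC)cc4
F2 | step 23 | (2S,3Z)-1-[(2R,3R)-3-(2-hydroxyethyl)-3-methyloxiran-2-yl]-3-methyl-4-{(2R)-5-oxo-4-[(4,4,5,5-tetramethyl-1,3,2-dioxaborolan-2-yl)methyl]-2,5-dihydrofuran-2-yl}but-3-en-2-yl 2-methylpropanoate | O=C1O[C@@H](C=C1CB2OC(C)(C)C(C)(C)O2)/C=C(/C)[C@@H](OC(=O)C(C)C)C[C@H]3O[C@]3(C)CCO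
F3 | step 23 | (2S,3Z)-3-methyl-1-[(2R,3R)-3-methyl-3-(2-oxoethyl)oxiran-2-yl]-4-{(2R)-5-oxo-4-[(4,4,5,5-tetramethyl-1,3,2-dioxaborolan-2-yl)methyl]-2,5-dihydrofuran-2-yl}but-3-en-2-yl 2-methylpropanoate | O=C1O[C@@H](C=C1CB2OC(C)(C)C(C)(C)O2)/C=C(/C)[C@@H](OC(=O)C(C)C)C[C@H]3O[C@]3(C)CC=O
F4 | step 24 | 8-ketone of 34: (1R,3S,6R,10R,7α-H)-1,10-epoxy-3-[(2-methylpropanoyl)oxy]-8-oxogermacra-4(Z),11(13)-dien-12,6-olide | C=C1C(=O)O[C@@H]2/C=C(/C)[C@@H](OC(=O)C(C)C)C[C@H]3O[C@]3(C)CC(=O)[C@@H]12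
F5 | step 24 | (1R,3S,6R,7R,8R,10R)-1,10-epoxy-8-hydroxy-3-[(2-methylpropanoyl)oxy]germacra-4(Z),11(13)-dien-12,6-olide (the 8β-alcohol) | C=C1C(=O)O[C@@H]2/C=C(/C)[C@@H](OC(=O)C(C)C)C[C@H]3O[C@]3(C)C[C@@H](O)[C@@H]12
F6 | step 17 | 2-[(2R,3R)-3-{2-[(4-methoxybenzyl)oxy]ethyl}-3-methyloxiran-2-yl]ethanol | OCC[C@H]1O[C@]1(C)CCOCc2ccc(OC)cc2
F7 | step 17 | [(2R,3R)-3-{2-[(4-methoxybenzyl)oxy]ethyl}-3-methyloxiran-2-yl]acetaldehyde | O=CC[C@H]1O[C@]1(C)CCOCc2ccc(OC)cc2
F8 | step 17 | (3S,4Z)-6-hydroxy-7-[(2R,3R)-3-{2-[(4-methoxybenzyl)oxy]ethyl}-3-methyloxiran-2-yl]-5-methylhepta-1,4-dien-3-yl 2-({[tert-butyl(dimethyl)silyl]oxy}methyl)prop-2-enoate, both epimers at C6 of the chain | C=C(CO[Si](C)(C)C(C)(C)C)C(=O)O[C@@H](C=C)/C=C(/C)C(O)C[C@H]1O[C@]1(C)CCOCc2ccc(OC)cc2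
F9 | step 17 | (3S,4Z)-7-[(2R,3R)-3-{2-[(4-methoxybenzyl)oxy]ethyl}-3-methyloxiran-2-yl]-5-methyl-6-oxohepta-1,4-dien-3-yl 2-({[tert-butyl(dimethyl)silyl]oxy}methyl)prop-2-enoate | C=C(CO[Si](C)(C)C(C)(C)C)C(=O)O[C@@H](C=C)/C=C(/C)C(=O)C[C@H]1O[C@]1(C)CCOCc2ccc(OC)cc2
F10 | step 17 | (3S,4Z,6S)-6-hydroxy-7-[(2R,3R)-3-{2-[(4-methoxybenzyl)oxy]ethyl}-3-methyloxiran-2-yl]-5-methylhepta-1,4-dien-3-yl 2-({[tert-butyl(dimethyl)silyl]oxy}methyl)prop-2-enoate | C=C(CO[Si](C)(C)C(C)(C)C)C(=O)O[C@@H](C=C)/C=C(/C)[C@@H](O)C[C@H]1O[C@]1(C)CCOCc2ccc(OC)cc2
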